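**Retrosynthetic overview**
1. Feature: ring A carries in sequence C1–CH3, C2–H, C3–H, C4–ring B, C5–C7 and C6–alkyne. The neighbouring C4 aryl and C5 carbon groups, followed by the unsubstituted C3 and C2, map onto C4, C3, C5 and C6 of a 4-aryl-2-pyrone-3-carboxylate.
2. The quinone methide (C7=ring D) comes from a triaryl carbinol by global O-demethylation and loss of water. The C7–anisyl bond comes from an aryllithium and a phenyl ketone, and the C7–phenyl bond (ring C) from PhMgBr and the aldehyde made from the C5 ester.
3. The C6–alkyne bond (to ring E) comes from Sonogashira coupling of the C6 triflate. Its oxygen is the methoxy group that the cycloaddition leaves beside the ester.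
4. Ring A comes from an inverse-electron-demand Diels–Alder reaction of pyrone 7 with ketene acetal 9 (bonds C5–C6 and C1–C2), followed by loss of CO2 and methanol.
5. Ring order: the four outer benzene rings are bought. The pyrone ring is built first (Knoevenagel condensation, aminomethylenation, lactonisation) and is converted into ring A. Ring D is unveiled last from an anisyl ring.

Key step: step 5

Remark on the chemistry: the target is taken exactly as drawn, with an unsubstituted phenyl ring on C7. It has no stereocentre and ring D is symmetric, so C7 is a racemic stereocentre only in 20, 24 and 25 and is erased afterwards.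

**Route**

Step 1
Reactants: 1 4′-methoxyacetophenone; 2 dimethyl malonate
Product: 3 dimethyl 2-[1-(4-methoxyphenyl)ethylidene]malonate
Conditions: TiCl4 (2 equiv), pyridine (4 equiv), THF, 0 °C → rt
Reagents that add atoms: none
Why: Knoevenagel condensation in its TiCl4/pyridine variant, in which the Lewis acid activates the aryl methyl ketone, forms the titanium enolate of the malonate and binds the water released, so that even a ketone condenses with a malonate.

Step 2
Reactants: 3 dimethyl 2-[1-(4-methoxyphenyl)ethylidene]malonate; 4 N,N-dimethylformamide dimethyl acetal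
Product: 5 dimethyl 2-[(2E)-3-(dimethylamino)-1-(4-methoxyphenyl)prop-2-en-1-ylidene]malonate
Conditions: 4 (2 equiv), DMF, 100 °C
Reagents that add atoms: none
Why: Aminomethylenation of a vinylogously C–H acidic methyl group by an amide acetal, in which both esters acidify the γ-protons of the alkylidene malonate and loss of two molecules of methanol gives the push–pull dienamine, E at the new enamine bond for steric reasons.

Step 3
Reactants: 5 dimethyl 2-[(2E)-3-(dimethylamino)-1-(4-methoxyphenyl)prop-2-en-1-ylidene]malonate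
Product: 7 methyl 4-(4-methoxyphenyl)-2-oxo-2H-pyran-3-carboxylate, via aldehyde 6 (not isolated)
Conditions: HCO2H–H2O (9:1), 80 °C
Reagents that add atoms: water, O
Why: Acid hydrolysis of the enamine gives aldehyde 6, whose enol oxygen attacks the ester lying cis to the chain (one of the two always does) in a 6-exo-trig lactonisation, and loss of methanol gives the conjugated 2-pyrone.

Step 4
Reactants: 8 trimethyl orthopropionate
Product: 9 1,1-dimethoxyprop-1-ene
Conditions: Al(OtBu)3 (0.4 equiv), neat, reflux under a fractionating column, distillation of the product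
Reagents that add atoms: none
Why: Dealcoholation of an orthoester to a ketene acetal, in which the aluminium alkoxide takes over one methoxy group and removes an α-proton while continuous distillation from the basic, acid-free melt removes tert-butanol and the sensitive product as they form.

Step 5
Reactants: 7 methyl 4-(4-methoxyphenyl)-2-oxo-2H-pyran-3-carboxylate; 9 1,1-dimethoxyprop-1-ene
Product: 12 methyl 2-methoxy-6-(4-methoxyphenyl)-3-methylbenzoate, via bridged lactone 10 (not isolated), via dihydroarene 11 (not isolated)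
Conditions: 9 (5 equiv), toluene, base-washed sealed tube, 110 → 140 °C
Reagents that add atoms: none
Why: The LUMO of pyrone 7, lowered by the lactone carbonyl and the C3 ester, pairs with the HOMO of the electron-rich alkene 9, and an asynchronous [4+2] cycloaddition joins the nucleophilic CH(CH3) carbon of 9 to pyrone C6 (ring A C1–C2) and the dimethoxy carbon to the ester-bearing pyrone C3 (ring A C5–C6), giving the 2-oxabicyclo[2.2.2]octenone 10. Retro-Diels–Alder extrusion of CO2 from 10 gives cyclohexadiene 11, and 1,2-elimination of methanol across C1–C6 aromatises it to 12. The closest known reaction type is the inverse-electron-demand Diels–Alder reaction of 2-pyrone-3-carboxylates with 1,1-dialkoxyalkenes, which delivers 2-alkoxybenzoates. Ring A is closed as a six-membered carbocycle by intermolecular [4+2] cycloaddition, four of its carbons coming from pyrone C3–C6 and two from 9. The three stereocentres of 10 and the one of 11 need no control, since all of them become sp2 carbons in 12. Only regioselectivity is needed, and polarisation secures it: the largest LUMO coefficient sits on the unsubstituted vinylogous acceptor terminus C6 and the largest HOMO coefficient on the methyl-bearing carbon of 9, so the oxygenated carbon ends next to the ester.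

Step 6
Reactants: 12 methyl 2-methoxy-6-(4-methoxyphenyl)-3-methylbenzoate
Product: 13 methyl 2-hydroxy-6-(4-methoxyphenyl)-3-methylbenzoate
Conditions: BCl3 (1.3 equiv), CH2Cl2, −78 → 0 °C; then H2O
Reagents that add atoms: none
Why: Chelation-directed aryl methyl ether cleavage, in which BCl3 is held between the ester carbonyl and the neighbouring methoxy oxygen in a six-membered chelate, so chloride dealkylates only this ether and the remote ring B ether and the ester remain.

Step 7
Reactants: 13 methyl 2-hydroxy-6-(4-methoxyphenyl)-3-methylbenzoate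
Product: 14 methyl 6-(4-methoxyphenyl)-3-methyl-2-{[(trifluoromethyl)sulfonyl]oxy}benzoate
Conditions: Tf2O (1.3 equiv), pyridine, CH2Cl2, 0 °C
Reagents that add atoms: trifluoromethanesulfonic anhydride, O=S(=O)(OS(=O)(=O)C(F)(F)F)C(F)(F)F
Why: O-Sulfonylation of a phenol with Tf2O and pyridine, a standard reaction also for hydrogen-bonded salicylates, and nothing else in 13 is nucleophilic enough to compete.

Step 8
Reactants: 14 methyl 6-(4-methoxyphenyl)-3-methyl-2-{[(trifluoromethyl)sulfonyl]oxy}benzoate; 15 4-ethynylanisole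
Product: 16 methyl 6-(4-methoxyphenyl)-2-[(4-methoxyphenyl)ethynyl]-3-methylbenzoate
Conditions: PdCl2(PPh3)2 (5 mol %), CuI (10 mol %), Et3N, DMF, 80 °C
Reagents that add atoms: none
Why: Sonogashira coupling, in which the ortho ester helps oxidative addition of zerovalent palladium into the C6–OTf bond and the copper acetylide of 15 brings a slim, linear group to the crowded position.

Step 9
Reactants: 16 methyl 6-(4-methoxyphenyl)-2-[(4-methoxyphenyl)ethynyl]-3-methylbenzoate
Product: 17 {6-(4-methoxyphenyl)-2-[(4-methoxyphenyl)ethynyl]-3-methylphenyl}methanol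
Conditions: i-Bu2AlH (3 equiv), CH2Cl2, −78 → 0 °C; then aq. potassium sodium tartrate
Reagents that add atoms: none
Why: Hydride reduction of an ester to the primary alcohol with i-Bu2AlH, which at or below 0 °C is far faster than hydroalumination of the diarylalkyne.

Step 10
Reactants: 17 {6-(4-methoxyphenyl)-2-[(4-methoxyphenyl)ethynyl]-3-methylphenyl}methanol
Product: 18 6-(4-methoxyphenyl)-2-[(4-methoxyphenyl)ethynyl]-3-methylbenzaldehyde
Conditions: Dess–Martin periodinane (1.2 equiv), CH2Cl2, 0 °C → rt
Reagents that add atoms: none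
Why: Dess–Martin oxidation of a primary benzylic alcohol stops at the aldehyde under nearly neutral conditions that leave the alkyne and the aryl ethers untouched.

Step 11
Reactants: 18 6-(4-methoxyphenyl)-2-[(4-methoxyphenyl)ethynyl]-3-methylbenzaldehyde; 19 phenylmagnesium bromide
Product: 20 (±)-{6-(4-methoxyphenyl)-2-[(4-methoxyphenyl)ethynyl]-3-methylphenyl}(phenyl)methanol
Conditions: PhMgBr (1.3 equiv), THF, −78 → 0 °C; then H2O
Reagents that add atoms: none
Why: Grignard 1,2-addition to a non-enolisable aldehyde forms the C7–phenyl bond, and the new C7 stereocentre is formed racemic on purpose because step 12 removes it.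

Step 12
Reactants: 20 (±)-{6-(4-methoxyphenyl)-2-[(4-methoxyphenyl)ethynyl]-3-methylphenyl}(phenyl)methanol
Product: 21 {6-(4-methoxyphenyl)-2-[(4-methoxyphenyl)ethynyl]-3-methylphenyl}(phenyl)methanone
Conditions: Dess–Martin periodinane (1.5 equiv), CH2Cl2, rt
Reagents that add atoms: none
Why: Dess–Martin oxidation of a secondary diaryl carbinol to the diaryl ketone, which works on hindered alcohols and needs no acid or metal that could activate the neighbouring alkyne.

Step 13
Reactants: 21 {6-(4-methoxyphenyl)-2-[(4-methoxyphenyl)ethynyl]-3-methylphenyl}(phenyl)methanone; 22 4-bromoanisole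
Product: 24 (±)-(4-methoxyphenyl){6-(4-methoxyphenyl)-2-[(4-methoxyphenyl)ethynyl]-3-methylphenyl}(phenyl)methanol, via 4-methoxyphenyllithium 23 (not isolated)
Conditions: 22 (2 equiv), n-BuLi (2 equiv), THF, −78 °C; then 21, −78 → 0 °C; then H2O at 0 °C
Reagents that add atoms: none
Why: Bromine–lithium exchange and 1,2-addition of the aryllithium to a non-enolisable diaryl ketone, whose carbonyl stays accessible because the alkynyl neighbour is linear and ring B is twisted away; the cold quench keeps the alkoxide from adding to the alkyne, and the racemic C7 stereocentre is erased in step 14.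

Step 14
Reactants: 24 (±)-(4-methoxyphenyl){6-(4-methoxyphenyl)-2-[(4-methoxyphenyl)ethynyl]-3-methylphenyl}(phenyl)methanol
Product: 26 selaginellin A, via triphenol carbinol 25 (not isolated)
Conditions: BBr3 (8 equiv), CH2Cl2, −78 → 0 °C; then ice–water
Reagents that add atoms: none
Why: BBr3 cleaves the three aryl methyl ethers (Lewis acid-assisted SN2 attack of bromide on methyl), and the 4-hydroxyphenyl carbinol level 25 loses water through its strongly stabilised 4-oxygenated trityl cation to give the fuchsone-type quinone methide, for which no alkene geometry arises because ring D is symmetric.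

**Compound list**
1 | 4′-methoxyacetophenone | CC(=O)c1ccc(OC)cc1 | starting material
2 | dimethyl malonate | COC(=O)CC(=O)OC | starting material
3 | dimethyl 2-[1-(4-methoxyphenyl)ethylidene]malonate | COC(=O)C(C(=O)OC)=C(C)c1ccc(OC)cc1 | intermediate
4 | N,N-dimethylformamide dimethyl acetal | COC(OC)N(C)C | starting material
5 | dimethyl 2-[(2E)-3-(dimethylamino)-1-(4-methoxyphenyl)prop-2-en-1-ylidene]malonate | COC(=O)C(C(=O)OC)=C(/C=C/N(C)C)c1ccc(OC)cc1 | intermediate
6 | dimethyl 2-[1-(4-methoxyphenyl)-3-oxopropylidene]malonate (reacts through its enol; not isolated) | COC(=O)C(C(=O)OC)=C(CC=O)c1ccc(OC)cc1 | intermediate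
7 | methyl 4-(4-methoxyphenyl)-2-oxo-2H-pyran-3-carboxylate | COC(=O)C1=C(c2ccc(OC)cc2)C=COC1=O | intermediate
8 | trimethyl orthopropionate | CCC(OC)(OC)OC | starting material
9 | 1,1-dimethoxyprop-1-ene | CC=C(OC)OC | intermediate
10 | methyl 8,8-dimethoxy-5-(4-methoxyphenyl)-7-methyl-3-oxo-2-oxabicyclo[2.2.2]oct-5-ene-4-carboxylate (diastereomer mixture; not isolated) | COC(=O)C12C(=O)OC(C=C1c1ccc(OC)cc1)C(C)C2(OC)OC | intermediate
11 | methyl 6,6-dimethoxy-2-(4-methoxyphenyl)-5-methylcyclohexa-1,3-diene-1-carboxylate (racemic; not isolated) | COC(=O)C1=C(c2ccc(OC)cc2)C=CC(C)C1(OC)OC | intermediate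
12 | methyl 2-methoxy-6-(4-methoxyphenyl)-3-methylbenzoate | COC(=O)c1c(OC)c(C)ccc1-c1ccc(OC)cc1 | intermediate
13 | methyl 2-hydroxy-6-(4-methoxyphenyl)-3-methylbenzoate | COC(=O)c1c(O)c(C)ccc1-c1ccc(OC)cc1 | intermediate
14 | methyl 6-(4-methoxyphenyl)-3-methyl-2-{[(trifluoromethyl)sulfonyl]oxy}benzoate | COC(=O)c1c(OS(=O)(=O)C(F)(F)F)c(C)ccc1-c1ccc(OC)cc1 | intermediate
15 | 4-ethynylanisole | C#Cc1ccc(OC)cc1 | starting material
16 | methyl 6-(4-methoxyphenyl)-2-[(4-methoxyphenyl)ethynyl]-3-methylbenzoate | COC(=O)c1c(C#Cc2ccc(OC)cc2)c(C)ccc1-c1ccc(OC)cc1 | intermediate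
17 | {6-(4-methoxyphenyl)-2-[(4-methoxyphenyl)ethynyl]-3-methylphenyl}methanol | OCc1c(C#Cc2ccc(OC)cc2)c(C)ccc1-c1ccc(OC)cc1 | intermediate
18 | 6-(4-methoxyphenyl)-2-[(4-methoxyphenyl)ethynyl]-3-methylbenzaldehyde | O=Cc1c(C#Cc2ccc(OC)cc2)c(C)ccc1-c1ccc(OC)cc1 | intermediate
19 | phenylmagnesium bromide | Br[Mg]c1ccccc1 | starting material
20 | (±)-{6-(4-methoxyphenyl)-2-[(4-methoxyphenyl)ethynyl]-3-methylphenyl}(phenyl)methanol | OC(c1ccccc1)c1c(C#Cc2ccc(OC)cc2)c(C)ccc1-c1ccc(OC)cc1 | intermediate
21 | {6-(4-methoxyphenyl)-2-[(4-methoxyphenyl)ethynyl]-3-methylphenyl}(phenyl)methanone | O=C(c1ccccc1)c1c(C#Cc2ccc(OC)cc2)c(C)ccc1-c1ccc(OC)cc1 | intermediate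
22 | 4-bromoanisole | COc1ccc(Br)cc1 | starting material
23 | 4-methoxyphenyllithium (not isolated) | [Li]c1ccc(OC)cc1 | intermediate
24 | (±)-(4-methoxyphenyl){6-(4-methoxyphenyl)-2-[(4-methoxyphenyl)ethynyl]-3-methylphenyl}(phenyl)methanol | OC(c1ccccc1)(c1ccc(OC)cc1)c1c(C#Cc2ccc(OC)cc2)c(C)ccc1-c1ccc(OC)cc1 | intermediate
25 | (±)-(4-hydroxyphenyl){6-(4-hydroxyphenyl)-2-[(4-hydroxyphenyl)ethynyl]-3-methylphenyl}(phenyl)methanol (not isolated) | OC(c1ccccc1)(c1ccc(O)cc1)c1c(C#Cc2ccc(O)cc2)c(C)ccc1-c1ccc(O)cc1 | intermediate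
26 | selaginellin A as drawn, 4-[{6-(4-hydroxyphenyl)-2-[(4-hydroxyphenyl)ethynyl]-3-methylphenyl}(phenyl)methylidene]cyclohexa-2,5-dien-1-one | Cc1ccc(-c2ccc(O)cc2)c(C(=C2C=CC(=O)C=C2)c2ccccc2)c1C#Cc1ccc(O)cc1 | target

**Step count**
Total step count: 14.
Longest linear sequence: 13 (steps 1–3 and 5–14). Step 4 is the only side branch.

**Steps most likely to fail**

1. Step 5 (key step).
What may go wrong: the bond to pyrone C3 creates a quaternary centre between the twisted C4 aryl group and the dimethoxy carbon, and the donor aryl group raises the pyrone LUMO. The cycloaddition may therefore be slow enough for thermal oligomerisation or adventitious hydrolysis of the ketene acetal to outrun it. Aromatisation may also stall at the dihydroarene stage.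
Fallback: it sets out from 4-bromoanisole 22 and comes back at 12.
- Ring A is bought instead of built, and the C4–ring B bond is made by carboxylate-directed C–H arylation.
- 2-Methoxy-3-methylbenzoic acid F1 (purchased) has only one free ortho C–H. It is heated with 22, [RuCl2(p-cymene)]2, PCy3 and K2CO3 in NMP at 120 °C to give 2-methoxy-6-(4-methoxyphenyl)-3-methylbenzoic acid F2.
- O-Alkylation of the hindered carboxylate with MeI and K2CO3 in DMF gives 12.

2. Step 14.
What may go wrong: during the exposure to BBr3 the C7 cation may close onto ring B by Friedel–Crafts ring closure to a fluorene skeleton. The boron halide or HBr may add across the electron-rich alkyne. Cleavage of the three ethers may also stay incomplete.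
Fallback: it sets out from triflate 14 and comes back at 25, which loses water to 26. The protecting groups are exchanged while neither the alkyne nor the carbinol is present, so the last step needs only fluoride.
- BBr3 (CH2Cl2, −78 → 0 °C) on 14 should give methyl 6-(4-hydroxyphenyl)-3-methyl-2-{[(trifluoromethyl)sulfonyl]oxy}benzoate F3.
- TBSCl and imidazole in DMF give its tert-butyldimethylsilyl ether F4.
- Sonogashira coupling with tert-butyl(4-ethynylphenoxy)dimethylsilane F5 (purchased) gives the bis-silylated alkynyl ester F6.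
- i-Bu2AlH gives the benzylic alcohol F7, and Dess–Martin periodinane gives the aldehyde F8.
- Phenylmagnesium bromide 19 gives the racemic secondary alcohol F9, and Dess–Martin periodinane gives the phenyl ketone F10.
- (4-Bromophenoxy)(tert-butyl)dimethylsilane F11 (purchased) is converted with n-BuLi at −78 °C into 4-(tert-butyldimethylsilyloxy)phenyllithium F12.
- Addition of F12 to F10 gives the racemic tris-silylated triaryl carbinol F13.
- Bu4NF in THF at 0 °C followed by acetic acid frees 25, which dehydrates to 26.

3. Step 8.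
What may go wrong: oxidative addition and transmetalation at the doubly flanked C6–O bond may be slow. Amine-induced S–O cleavage of the sulfonate and copper-mediated oxidative dimerisation of the alkyne would then consume both partners.
Fallback: it sets out from 14 and 15 and comes back at 16.
- The copper and amine system is replaced by a Negishi alkynylation with a preformed organozinc reagent.
- Compound 15 is deprotonated with n-BuLi in THF at −78 °C to lithium (4-methoxyphenyl)acetylide F14.
- ZnCl2 converts F14 into [(4-methoxyphenyl)ethynyl]zinc chloride F15.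
- F15 is coupled with 14 under Pd(OAc)2 and XPhos in THF at 60 °C to give 16.

**Further compounds**
F1 | step 5 | 2-methoxy-3-methylbenzoic acid (purchased) | COc1c(C)cccc1C(=O)O
F2 | step 5 | 2-methoxy-6-(4-methoxyphenyl)-3-methylbenzoic acid | COc1ccc(cc1)-c1ccc(C)c(OC)c1C(=O)O
F3 | step 14 | methyl 6-(4-hydroxyphenyl)-3-methyl-2-{[(trifluoromethyl)sulfonyl]oxy}benzoate | COC(=O)c1c(OS(=O)(=O)C(F)(F)F)c(C)ccc1-c1ccc(O)cc1
F4 | step 14 | methyl 6-[4-(tert-butyldimethylsilyloxy)phenyl]-3-methyl-2-{[(trifluoromethyl)sulfonyl]oxy}benzoate | COC(=O)c1c(OS(=O)(=O)C(F)(F)F)c(C)ccc1-c1ccc(O[Si](C)(C)C(C)(C)C)cc1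
F5 | step 14 | tert-butyl(4-ethynylphenoxy)dimethylsilane (purchased) | C#Cc1ccc(O[Si](C)(C)C(C)(C)C)cc1
F6 | step 14 | methyl 6-[4-(tert-butyldimethylsilyloxy)phenyl]-2-{[4-(tert-butyldimethylsilyloxy)phenyl]ethynyl}-3-methylbenzoate | COC(=O)c1c(C#Cc2ccc(O[Si](C)(C)C(C)(C)C)cc2)c(C)ccc1-c1ccc(O[Si](C)(C)C(C)(C)C)cc1
F7 | step 14 | (6-[4-(tert-butyldimethylsilyloxy)phenyl]-2-{[4-(tert-butyldimethylsilyloxy)phenyl]ethynyl}-3-methylphenyl)methanol | OCc1c(C#Cc2ccc(O[Si](C)(C)C(C)(C)C)cc2)c(C)ccc1-c1ccc(O[Si](C)(C)C(C)(C)C)cc1
F8 | step 14 | 6-[4-(tert-butyldimethylsilyloxy)phenyl]-2-{[4-(tert-butyldimethylsilyloxy)phenyl]ethynyl}-3-methylbenzaldehyde | O=Cc1c(C#Cc2ccc(O[Si](C)(C)C(C)(C)C)cc2)c(C)ccc1-c1ccc(O[Si](C)(C)C(C)(C)C)cc1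
F9 | step 14 | (±)-(6-[4-(tert-butyldimethylsilyloxy)phenyl]-2-{[4-(tert-butyldimethylsilyloxy)phenyl]ethynyl}-3-methylphenyl)(phenyl)methanol | OC(c1ccccc1)c1c(C#Cc2ccc(O[Si](C)(C)C(C)(C)C)cc2)c(C)ccc1-c1ccc(O[Si](C)(C)C(C)(C)C)cc1
F10 | step 14 | (6-[4-(tert-butyldimethylsilyloxy)phenyl]-2-{[4-(tert-butyldimethylsilyloxy)phenyl]ethynyl}-3-methylphenyl)(phenyl)methanone | O=C(c1ccccc1)c1c(C#Cc2ccc(O[Si](C)(C)C(C)(C)C)cc2)c(C)ccc1-c1ccc(O[Si](C)(C)C(C)(C)C)cc1
F11 | step 14 | (4-bromophenoxy)(tert-butyl)dimethylsilane (purchased) | CC(C)(C)[Si](C)(C)Oc1ccc(Br)cc1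
F12 | step 14 | 4-(tert-butyldimethylsilyloxy)phenyllithium | [Li]c1ccc(O[Si](C)(C)C(C)(C)C)cc1
F13 | step 14 | (±)-[4-(tert-butyldimethylsilyloxy)phenyl](6-[4-(tert-butyldimethylsilyloxy)phenyl]-2-{[4-(tert-butyldimethylsilyloxy)phenyl]ethynyl}-3-methylphenyl)(phenyl)methanol | OC(c1ccccc1)(c1ccc(O[Si](C)(C)C(C)(C)C)cc1)c1c(C#Cc2ccc(O[Si](C)(C)C(C)(C)C)cc2)c(C)ccc1-c1ccc(O[Si](C)(C)C(C)(C)C)cc1
F14 | step 8 | lithium (4-methoxyphenyl)acetylide | [Li]C#Cc1ccc(OC)cc1
F15 | step 8 | [(4-methoxyphenyl)ethynyl]zinc chloride | Cl[Zn]C#Cc1ccc(OC)cc1
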